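**The wrong column.** It is tempting to follow the target, but at 3.00 min in the midnight run it holds 3.2%, far less than the 43.8% of over-reaction product, and the substrate holds 47.8%. So the contest is between those two.

| setting | midnight | spring | alder | cedar |
|---|---|---|---|---|
| substrate | 0.25 M | 0.25 M | 0.25 M | 0.25 M |
| reagent in the second phase | 0.43 M | 0.65 M | 0.280 M | 0.550 M |
| remark | run made earlier | run made earlier |  |  |
| time |  |  | 4.0 min | 4.0 min |
| volume of the second phase over the first |  |  | 2.0 | 2.0 |

| run | time / min | target / % | over-reaction product / % | substrate / % | isomer of the product / % | over-reacted product / % |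
|---|---|---|---|---|---|---|
| midnight | 0.500 | 5.6 | 4.5 | 88.0 | 0.4 | 0.9 |
| midnight | 1.00 | 7.0 | 15.7 | 76.0 | 0.7 | 1.4 |
| midnight | 1.50 | 5.6 | 25.2 | 65.6 | 1.9 | 1.8 |
| midnight | 2.50 | 3.6 | 39.3 | 52.6 | 1.9 | 2.2 |
| midnight | 3.00 | 3.2 | 43.8 | 47.8 | 2.5 | 2.5 |
| spring | 0.250 | 4.9 | 1.4 | 92.9 | 0 | 0.1 |
| spring | 0.417 | 8.2 | 5.2 | 86.2 | 0.9 | 0.3 |
| spring | 0.833 | 9.9 | 17.6 | 71.2 | 0.9 | 1.9 |
| spring | 1.33 | 8.1 | 29.7 | 57.4 | 1.3 | 2.7 |
| spring | 3.00 | 3.1 | 56.8 | 31.6 | 2.9 | 5.2 |

(each reading ± 0.3 percentage points)

- which of these there is most of at the end, counted by the substrate in it, alder (over-reacted product / isomer of the product / over-reaction product / target / substrate)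
- which of these there is most of at the end, counted by the substrate in it, cedar (over-reacted product / isomer of the product / over-reaction product / target / substrate)
- amount of the one of these that there is most of at the end, in percent of the substrate charged, alder
- amount of the one of these that there is most of at the end, in percent of the substrate charged, cedar

- in the second phase: reagent in the second phase; everything else is in the first
- charges count per volume of the first phase; a concentration in a rate is the amount of a species over the volume of its own phase; every rate counts per litre of the first phase
- the earlier runs were read with a standard deviation of 0.3 percentage points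
- the earlier runs hold the two phases in the same ratio of volumes as the flask asked about

**One number.** I take substrate loss as pseudo-first-order, proportional to charged reagent, and fold charge and time into the exposure N = κ[reagent in the second phase]t, so substrate left is exp(−N). The last readings give κ as 0.00954 M⁻¹ s⁻¹ (midnight) and 0.00985 M⁻¹ s⁻¹ (spring), on average 0.00969 M⁻¹ s⁻¹.

**The crossing.** Target, isomer and over-reacted product together hold 8.20% at midnight's last reading. If substrate and over-reaction product share the remainder equally, N stands at 0.779, the crossing exposure, where the lead changes hands.

**Reading off.** Alder reaches 0.651, below the crossing, so I expect substrate to lead at 52.2%. Cedar reaches 1.28, above it, so I expect over-reaction product to lead at 64.0%.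

**One enough?** Midnight's κ read at 1.50 min is 0.0109 M⁻¹ s⁻¹, above the late value, so κ falls with time and my exposures are probably overshot, which makes my substrate for alder too low and my over-reaction product for cedar too high. Yet alder crosses only at κ = 0.0116 M⁻¹ s⁻¹, above even that early reading. The number serves for the leader, less well for the amount.

**The forecast.** It gives substrate at 55% for alder and over-reaction product at 60.5% for cedar, holding that “Substrate loss scales with reagent”. Its leaders are mine, and its amounts lie on the side my test points to.

**The result.** Alder ends with substrate at 55.8%, cedar with over-reaction product at 60.3%.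

    substrate + reagent in the reaction phase → target (k = 0.0428 M⁻¹ s⁻¹)
    target ⇌ isomer of the product (K = 1.67, k = 0.00324 s⁻¹)
    target → over-reaction product (k = 0.0501 s⁻¹)
    reagent in the reaction phase → decomposed reagent (k = 0.00362 s⁻¹)
    reagent in the reaction phase ⇌ reagent in the second phase, rate k5*([reagent in the reaction phase] - [reagent in the second phase]/K5) per volume of the first phase (partition coefficient = 0.950, kL = 0.0813 s⁻¹)
    reagent in the reaction phase + target → over-reacted product (k = 0.0291 M⁻¹ s⁻¹)

In alder the over-reaction product stands at 39.0%. The exposures these amounts imply, 0.583 for alder and 1.21 for cedar, lie on either side of 0.779. Cedar read at 1.0 min has N = 0.320, below the crossing, and there substrate leads with 70.2% against 18.8% of over-reaction product.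

The earlier runs and the new flask are simulated with made-up constants; scatter was added.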